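Cuts (C1 = oxirane carbon bearing C7H2O, C2 = carbinol, C3 = benzoyloxy carbon, C4=C5 = ring alkene, C6 = oxirane CH): first the two benzoate C–O bonds, then ring bond C4=C5, then both C–O bonds of the C1–C6 oxirane, then C5=CH2 and C1=C6, leaving a C7–C1–C2–C3–C4 ketone excised from C1–C5 of D-fructose.
Forward: fructose is fixed as an acetonide-bridged methyl furanoside; zinc opens the furanoside and methanolysis the dioxane; a butenolide is closed and reopened to fix the Z alkene; the oxirane is closed on the open chain; the cyclohexene is closed last by metathesis; the benzoates go on at the end.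
Stereochemistry: C2 and C3 are C3 and C4 of D-fructose, carried through untouched; C1 and C6 arise together in the epoxidation, steered by the C2 carbinol; the cis disposition of the two alkenyl arms on the oxirane comes from the ring-enforced Z geometry.
Enabling feature: the C2 hydroxyl is attached next to oxirane carbon C1 and lies anti to the C1–C6 oxirane oxygen on the six-membered ring; while the ring is still open between C4 and C5 it is the allylic hydroxyl of a (Z)-trisubstituted C1=C6 alkene and can deliver a peracid to exactly that face, whereas on the closed cyclohexene it would deliver syn.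

Key step: step 11

Remark: step 1 gives a mixture of methyl fructofuranoside anomers; it is assumed that the mixture can be taken into step 2 as such, because only the α-anomer can form the 1,3-acetal, and 2 denotes that anomer.
Abbreviations: TBS = tert-butyldimethylsilyl, MOP = 2-methoxypropan-2-yl, Bz = benzoyl, CSA = camphorsulfonic acid, PPTS = pyridinium p-toluenesulfonate.

Step 1
Reactants: 1 D-fructose
Product: 2 methyl α-D-fructofuranoside
Conditions: MeOH, H2SO4 (cat.), rt, about 1 h; then NaHCO3
Reagents that add atoms: methanol, CO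
Why: Fischer glycosidation under kinetic control should trap the ketose as its methyl furanosides before ring expansion to the pyranoside, the anomeric centre forming as a mixture of which the α-anomer (C1 and O3 on the same ring face) is the one used, while C3, C4 and C5 are not touched.

Step 2
Reactants: 2 methyl α-D-fructofuranoside
Product: 3 methyl 1,3-O-isopropylidene-α-D-fructofuranoside
Conditions: 2,2-dimethoxypropane, TsOH·H2O (cat.), DMF, rt; then Et3N
Reagents that add atoms: 2,2-dimethoxypropane, COC(C)(C)OC
Why: Acid-catalysed transacetalisation should close a cis-fused 1,3-dioxane only across O1 and O3 of the α-furanoside, because the trans 3,4-diol and the 4,6-pair cannot be bridged without strain, so O4 and O6 stay free and no stereocentre is created.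

Step 3
Reactants: 3 methyl 1,3-O-isopropylidene-α-D-fructofuranoside
Product: 4 methyl 6-deoxy-6-iodo-1,3-O-isopropylidene-α-D-fructofuranoside
Conditions: I2, PPh3, imidazole, THF, 0 °C to rt
Reagents that add atoms: iodine, II
Why: In this Garegg–Samuelsson (Appel-type) iodination the alkoxyphosphonium ion is displaced by iodide in an SN2 step that is fast only at the unhindered primary C6, the imidazole buffer protecting the acetal and the ketoside and the secondary 4-hydroxyl remaining free.

Step 4
Reactants: 4 methyl 6-deoxy-6-iodo-1,3-O-isopropylidene-α-D-fructofuranoside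
Product: 5 methyl 4-O-TBS-6-deoxy-6-iodo-1,3-O-isopropylidene-α-D-fructofuranoside
Conditions: TBSCl, imidazole, DMF, rt
Reagents that add atoms: tert-butyldimethylsilyl chloride, CC(C)(C)[Si](C)(C)Cl
Why: Imidazole-promoted silyl ether formation on the only remaining hydroxyl installs a group that is expected to survive zinc, ylides, i-Bu2AlH, peracid and the ruthenium carbene and to leave with fluoride at the end.

Step 5
Reactants: 5 methyl 4-O-TBS-6-deoxy-6-iodo-1,3-O-isopropylidene-α-D-fructofuranoside
Product: 7 (4S)-4-[(1R)-1-(TBSO)prop-2-en-1-yl]-2,2-dimethyl-1,3-dioxan-5-one, via alkylzinc iodide 6 (not isolated)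
Conditions: Zn dust (acid-washed), THF/H2O 4:1, ultrasound, 40 °C
Reagents that add atoms: none
Why: In this Bernet–Vasella reductive fragmentation zinc inserts into the C6–I bond, the organozinc expels the ring oxygen from C5 by β-elimination to create the C5=C6 vinyl group, and the resulting C2 hemiketal alkoxide ejects methoxide to unveil the ketone inside the intact dioxane, the near-neutral medium being expected to leave the α-centre (fructose C3) and the β-silyloxy centre (fructose C4) unchanged.

Step 6
Reactants: 7 (4S)-4-[(1R)-1-(TBSO)prop-2-en-1-yl]-2,2-dimethyl-1,3-dioxan-5-one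
Product: 8 (3S,4R)-4-(TBSO)-1,3-dihydroxyhex-5-en-2-one
Conditions: CSA (0.1 equiv), MeOH, 0 °C to rt; then Et3N
Reagents that add atoms: none
Why: Acid-catalysed acetal exchange with methanol should remove the six-membered acetonide much faster than it solvolyses the hindered secondary allylic silyl ether, and no bond to C3 or C4 is broken.

Step 7
Reactants: 8 (3S,4R)-4-(TBSO)-1,3-dihydroxyhex-5-en-2-one
Product: 9 (3S,4R)-1,4-bis(TBSO)-3-hydroxyhex-5-en-2-one
Conditions: TBSCl (1.05 equiv), imidazole, CH2Cl2, −20 to 0 °C
Reagents that add atoms: tert-butyldimethylsilyl chloride, CC(C)(C)[Si](C)(C)Cl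
Why: Kinetically controlled silylation should take the primary C1 hydroxyl in preference to the secondary C3 hydroxyl, which is flanked by the ketone and the silyloxy-bearing C4, leaving exactly the hydroxyl that the next step must acylate.

Step 8
Reactants: 9 (3S,4R)-1,4-bis(TBSO)-3-hydroxyhex-5-en-2-one; 10 (triphenylphosphoranylidene)ketene
Product: 12 (5R)-5-[(1R)-1-(TBSO)prop-2-en-1-yl]-4-[(TBSO)methyl]furan-2(5H)-one, via ester ylide 11 (not isolated)
Conditions: 10 (1.2 equiv), toluene, 80 °C
Reagents that add atoms: (triphenylphosphoranylidene)ketene 10, O=C=C=P(c1ccccc1)(c1ccccc1)c1ccccc1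
Why: In this cumulated-ylide cascade the free hydroxyl adds across the ketene C=C to give an ester-stabilised phosphorane that closes the five-membered ring by intramolecular Wittig olefination of the neighbouring ketone, so the new C1=C6 bond is locked with the C2 oxygen and the future C5 cis inside the butenolide, and the base-free medium should leave the γ-centre untouched.

Step 9
Reactants: 12 (5R)-5-[(1R)-1-(TBSO)prop-2-en-1-yl]-4-[(TBSO)methyl]furan-2(5H)-one
Product: 13 (5R)-5-[(1R)-1-(TBSO)prop-2-en-1-yl]-4-[(TBSO)methyl]-2,5-dihydrofuran-2-ol (both hemiacetal epimers)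
Conditions: i-Bu2AlH (1.1 equiv), CH2Cl2, −78 °C; then aq. KNaC4H4O6
Reagents that add atoms: none
Why: Partial 1,2-reduction of a lactone by i-Bu2AlH at −78 °C stops at the aluminium hemiacetal, which a non-acidic tartrate work-up releases as the lactol, whose new hemiacetal centre forms as a mixture that is of no consequence because that carbon becomes sp2 in the next step.

Step 10
Reactants: 13 (5R)-5-[(1R)-1-(TBSO)prop-2-en-1-yl]-4-[(TBSO)methyl]-2,5-dihydrofuran-2-ol
Product: 15 (3R,4R,5Z)-3-(TBSO)-5-[(TBSO)methyl]octa-1,5,7-trien-4-ol, via open-chain (Z)-hydroxy enal 14 (not isolated)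
Conditions: Ph3PCH3Br, n-BuLi, THF, 0 °C; then crude 13, 0 °C to rt
Reagents that add atoms: methyltriphenylphosphonium bromide, C[P+](c1ccccc1)(c1ccccc1)c1ccccc1.[Br-]
Why: In this Wittig methylenation of a lactol the alkoxide of 13 equilibrates with the open (Z)-enal, whose aldehyde is trapped by the non-stabilised ylide, so the ring-fixed Z geometry is transferred to the open chain and the former ring oxygen emerges as the free C2 hydroxyl, the lithium counter-ion and low temperature serving to suppress silyl migration to that alkoxide.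

Step 11
Reactants: 15 (3R,4R,5Z)-3-(TBSO)-5-[(TBSO)methyl]octa-1,5,7-trien-4-ol
Product: 16 (1S,2R)-2-(TBSO)-1-[(2R,3S)-2-[(TBSO)methyl]-3-ethenyloxiran-2-yl]but-3-en-1-ol
Conditions: mCPBA (1.1 equiv), NaHCO3 (solid), CH2Cl2, −20 to 0 °C
Reagents that add atoms: 3-chloroperbenzoic acid, O=C(OO)c1cccc(Cl)c1
Why: The peracid, held by a hydrogen bond to the C2 hydroxyl, hands its terminal oxygen to C1=C6 through a concerted butterfly transition state, the closest known reaction type being the Henbest-type hydroxyl-directed peracid epoxidation of acyclic (Z)-allylic alcohols, which is threo-selective. The oxirane is the only ring closed, by direct transfer of one oxygen atom with both C–O bonds forming on the same face in one event and no ionic intermediate. C1 and C6 are created together: their mutual relation follows from the Z geometry and the syn addition, and their sense relative to C2 follows from allylic 1,3-strain between the C6 vinyl group (cis to C2) and the substituents on C2, which holds C2–H in the alkene plane, places the hydroxyl on one face at the roughly 120° dihedral angle a peracid prefers and the C3 chain on the other, so that oxygen should arrive on the hydroxyl face. The step needs face selectivity, which the C2 stereocentre secures as described, and site selectivity, which is secured because C1=C6 is the only trisubstituted and hydroxyl-bearing alkene while both terminal vinyl groups are monosubstituted and slow. Solid NaHCO3 is there to keep the 3-chlorobenzoic acid from opening the new vinyl oxirane.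

Step 12
Reactants: 16 (1S,2R)-2-(TBSO)-1-[(2R,3S)-2-[(TBSO)methyl]-3-ethenyloxiran-2-yl]but-3-en-1-ol
Product: 17 (1R,2S,3R,6S)-3-(TBSO)-1-[(TBSO)methyl]-7-oxabicyclo[4.1.0]hept-4-en-2-ol
Conditions: second-generation Grubbs catalyst [1,3-bis(2,4,6-trimethylphenyl)imidazolidin-2-ylidene](PCy3)Cl2Ru=CHPh (5 mol %), CH2Cl2 (0.005 M), 40 °C
Reagents that add atoms: none
Why: Ring-closing olefin metathesis should join the two monosubstituted vinyl groups, which the oxirane holds cis, into the six-membered ring at C4=C5 with loss of ethylene, the ruthenium carbene tolerating the oxirane, the free hydroxyl and the silyl ethers and touching no stereocentre.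

Step 13
Reactants: 17 (1R,2S,3R,6S)-3-(TBSO)-1-[(TBSO)methyl]-7-oxabicyclo[4.1.0]hept-4-en-2-ol
Product: 18 (1S,2S,3R,6S)-3-(TBSO)-1-[(TBSO)methyl]-2-(MOP-oxy)-7-oxabicyclo[4.1.0]hept-4-ene
Conditions: 2-methoxypropene, PPTS (cat.), CH2Cl2, 0 °C; then Et3N
Reagents that add atoms: 2-methoxypropene, C=C(C)OC
Why: Acid-catalysed addition of the lone hydroxyl to an enol ether gives an achiral mixed acetal under conditions too mild to open the oxirane, so that the later benzoylation can reach only O7 and O3.

Step 14
Reactants: 18 (1S,2S,3R,6S)-3-(TBSO)-1-[(TBSO)methyl]-2-(MOP-oxy)-7-oxabicyclo[4.1.0]hept-4-ene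
Product: 19 (1S,2S,3R,6S)-1-(hydroxymethyl)-2-(MOP-oxy)-7-oxabicyclo[4.1.0]hept-4-en-3-ol
Conditions: Bu4NF, THF, 0 °C to rt
Reagents that add atoms: none
Why: Fluoride-driven desilylation (formation of the strong Si–F bond) should remove both silyl ethers while the mixed acetal, the alkene and the oxirane are inert to fluoride in dry THF at this temperature.

Step 15
Reactants: 19 (1S,2S,3R,6S)-1-(hydroxymethyl)-2-(MOP-oxy)-7-oxabicyclo[4.1.0]hept-4-en-3-ol
Product: 20 [(1S,2S,3R,6S)-3-(benzoyloxy)-2-(MOP-oxy)-7-oxabicyclo[4.1.0]hept-4-en-1-yl]methyl benzoate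
Conditions: BzCl (2.5 equiv), Et3N, DMAP (cat.), CH2Cl2, 0 °C to rt
Reagents that add atoms: benzoyl chloride, O=C(Cl)c1ccccc1
Why: DMAP-catalysed acylation through the N-benzoylpyridinium ion esterifies the primary C7 and the allylic C3 hydroxyls, the amine base keeping the medium non-acidic so that the mixed acetal on O2 stays in place.

Step 16
Reactants: 20 [(1S,2S,3R,6S)-3-(benzoyloxy)-2-(MOP-oxy)-7-oxabicyclo[4.1.0]hept-4-en-1-yl]methyl benzoate
Product: 21 [(1R,2S,3R,6S)-3-(benzoyloxy)-2-hydroxy-7-oxabicyclo[4.1.0]hept-4-en-1-yl]methyl benzoate (CNP0192269.6)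
Conditions: PPTS (cat.), MeOH, 0 °C
Reagents that add atoms: none
Why: The mixed acetal is among the most acid-labile hydroxyl protections and should leave by acetal exchange with methanol under weak-acid catalysis at 0 °C, conditions under which benzoates are not expected to migrate nor the oxirane to open.

Compound list
1 | D-fructose (drawn as the open keto form) | OCC(=O)[C@@H](O)[C@H](O)[C@H](O)CO | starting material
2 | methyl α-D-fructofuranoside | CO[C@]1(CO)[C@@H](O)[C@H](O)[C@@H](CO)O1 | intermediate
3 | methyl 1,3-O-isopropylidene-α-D-fructofuranoside | CO[C@]12COC(C)(C)O[C@H]1[C@H](O)[C@@H](CO)O2 | intermediate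
4 | methyl 6-deoxy-6-iodo-1,3-O-isopropylidene-α-D-fructofuranoside | CO[C@]12COC(C)(C)O[C@H]1[C@H](O)[C@@H](CI)O2 | intermediate
5 | methyl 4-O-TBS-6-deoxy-6-iodo-1,3-O-isopropylidene-α-D-fructofuranoside | CO[C@]12COC(C)(C)O[C@H]1[C@H](O[Si](C)(C)C(C)(C)C)[C@@H](CI)O2 | intermediate
6 | alkylzinc iodide formed from 5 at C6 (not isolated) | CO[C@]12COC(C)(C)O[C@H]1[C@H](O[Si](C)(C)C(C)(C)C)[C@@H](C[Zn]I)O2 | intermediate
7 | (4S)-4-[(1R)-1-(TBSO)prop-2-en-1-yl]-2,2-dimethyl-1,3-dioxan-5-one | C=C[C@@H](O[Si](C)(C)C(C)(C)C)[C@@H]1OC(C)(C)OCC1=O | intermediate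
8 | (3S,4R)-4-(TBSO)-1,3-dihydroxyhex-5-en-2-one | C=C[C@@H](O[Si](C)(C)C(C)(C)C)[C@H](O)C(=O)CO | intermediate
9 | (3S,4R)-1,4-bis(TBSO)-3-hydroxyhex-5-en-2-one | C=C[C@@H](O[Si](C)(C)C(C)(C)C)[C@H](O)C(=O)CO[Si](C)(C)C(C)(C)C | intermediate
10 | (triphenylphosphoranylidene)ketene | O=C=C=P(c1ccccc1)(c1ccccc1)c1ccccc1 | starting material
11 | (3S,4R)-1,4-bis(TBSO)-2-oxohex-5-en-3-yl (triphenylphosphoranylidene)acetate (not isolated) | C=C[C@@H](O[Si](C)(C)C(C)(C)C)[C@H](OC(=O)C=P(c1ccccc1)(c1ccccc1)c1ccccc1)C(=O)CO[Si](C)(C)C(C)(C)C | intermediate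
12 | (5R)-5-[(1R)-1-(TBSO)prop-2-en-1-yl]-4-[(TBSO)methyl]furan-2(5H)-one | C=C[C@@H](O[Si](C)(C)C(C)(C)C)[C@@H]1OC(=O)C=C1CO[Si](C)(C)C(C)(C)C | intermediate
13 | (5R)-5-[(1R)-1-(TBSO)prop-2-en-1-yl]-4-[(TBSO)methyl]-2,5-dihydrofuran-2-ol, both epimers at the hemiacetal carbon | C=C[C@@H](O[Si](C)(C)C(C)(C)C)[C@@H]1OC(O)C=C1CO[Si](C)(C)C(C)(C)C | intermediate
14 | (2Z,4R,5R)-5-(TBSO)-4-hydroxy-3-[(TBSO)methyl]hepta-2,6-dienal (not isolated) | C=C[C@@H](O[Si](C)(C)C(C)(C)C)[C@H](O)/C(CO[Si](C)(C)C(C)(C)C)=C\C=O | intermediate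
15 | (3R,4R,5Z)-3-(TBSO)-5-[(TBSO)methyl]octa-1,5,7-trien-4-ol | C=C[C@@H](O[Si](C)(C)C(C)(C)C)[C@H](O)/C(CO[Si](C)(C)C(C)(C)C)=C\C=C | intermediate
16 | (1S,2R)-2-(TBSO)-1-[(2R,3S)-2-[(TBSO)methyl]-3-ethenyloxiran-2-yl]but-3-en-1-ol | CC(C)(C)[Si](C)(C)OC[C@@]1(O[C@H]1C=C)[C@@H](O)[C@H](O[Si](C)(C)C(C)(C)C)C=C | intermediate
17 | (1R,2S,3R,6S)-3-(TBSO)-1-[(TBSO)methyl]-7-oxabicyclo[4.1.0]hept-4-en-2-ol | CC(C)(C)[Si](C)(C)OC[C@]12O[C@H]1C=C[C@@H](O[Si](C)(C)C(C)(C)C)[C@@H]2O | intermediate
18 | MOP ether of 17 at O2, (1S,2S,3R,6S); same spatial arrangement as 17, the C1 descriptor changing only through the priority rules | CC(C)(C)[Si](C)(C)OC[C@]12O[C@H]1C=C[C@@H](O[Si](C)(C)C(C)(C)C)[C@@H]2OC(C)(C)OC | intermediate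
19 | (1S,2S,3R,6S)-1-(hydroxymethyl)-2-(MOP-oxy)-7-oxabicyclo[4.1.0]hept-4-en-3-ol | OC[C@]12O[C@H]1C=C[C@@H](O)[C@@H]2OC(C)(C)OC | intermediate
20 | [(1S,2S,3R,6S)-3-(benzoyloxy)-2-(MOP-oxy)-7-oxabicyclo[4.1.0]hept-4-en-1-yl]methyl benzoate | O=C(OC[C@]12O[C@H]1C=C[C@@H](OC(=O)c1ccccc1)[C@@H]2OC(C)(C)OC)c1ccccc1 | intermediate
21 | [(1R,2S,3R,6S)-3-(benzoyloxy)-2-hydroxy-7-oxabicyclo[4.1.0]hept-4-en-1-yl]methyl benzoate, CNP0192269.6; oxirane oxygen anti to the C2 hydroxyl, C2 and C3 oxygens trans | O=C(OC[C@]12O[C@H]1C=C[C@@H](OC(=O)c1ccccc1)[C@@H]2O)c1ccccc1 | target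

Total step count: 16. Longest linear sequence: 16 steps, from D-fructose 1 (10 is a purchased reagent).

Steps most likely to fail

Step 10. The lactol 13 may lose water to the aromatic furan (acid traces, silica, standing), or the ylide may act only as a base, so that little open enal is olefinated. The fallback sets out from 12 and comes back at 15. Excess i-Bu2AlH reduces 12 past the lactol stage to (2Z,4R,5R)-5-(TBSO)-3-[(TBSO)methyl]hepta-2,6-diene-1,4-diol F1. Both hydroxyls are silylated with Et3SiOTf and 2,6-lutidine to the bis(triethylsilyl) ether F2. Swern conditions ((COCl)2, DMSO, then Et3N), known to cleave and oxidise a primary triethylsilyl ether while sparing secondary silyl ethers and primary TBS ethers, should give the O-silylated (Z)-enal F3, which cannot close to a lactol or a furan. Methylenation with Ph3P=CH2 gives the triethylsilyl ether of the dienol F4, and PPTS in MeOH at 0 °C removes the triethylsilyl group selectively to deliver 15.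

Step 11. Facial discrimination may be incomplete, with oxygen also delivered to the face of the C3 chain, or the acid by-product may open the vinyl oxirane. The fallback sets out from 15 and comes back at 18. The directing hydroxyl is capped with 2-methoxypropene and PPTS to give the MOP ether of the dienol F5, and the face is then chosen by the reagent through a Shi epoxidation: a dioxirane generated from KHSO5 and a fructose-derived ketone catalyst, buffered with K2CO3 near pH 10.5 in MeCN/dimethoxymethane/H2O at 0 °C. The L-fructose-derived enantiomer of the ketone is used, because the spiro transition-state model predicts that it attacks the required face of this trisubstituted alkene. Under these basic, acid-free conditions it should give the MOP-capped divinyl oxirane F6, and ring-closing metathesis of F6 under the conditions of step 12 gives 18 directly.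

Step 6. Under the acid the free 1,3-dihydroxy ketone may isomerise through its enediol, form hemiketal dimers, or lose or shift the secondary silyl group. The fallback sets out from 5 and comes back at 9; it changes the order of events so that the ketone is unveiled only after O1 is protected. CSA in MeOH removes the acetonide from the robust glycoside 5 to give methyl 4-O-TBS-6-deoxy-6-iodo-α-D-fructofuranoside F7; any anomerisation would be harmless because C2 becomes the ketone carbon. TBSCl and imidazole at low temperature silylate the primary O1 to give methyl 1,4-di-O-TBS-6-deoxy-6-iodo-α-D-fructofuranoside F8. The zinc fragmentation of step 5 applied to F8 then delivers 9 in one operation, bypassing 7 and 8.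

Further compounds
F1 | step 10 | (2Z,4R,5R)-5-(TBSO)-3-[(TBSO)methyl]hepta-2,6-diene-1,4-diol | C=C[C@@H](O[Si](C)(C)C(C)(C)C)[C@H](O)/C(CO[Si](C)(C)C(C)(C)C)=C\CO
F2 | step 10 | 1,4-bis(triethylsilyl) ether of F1 | C=C[C@@H](O[Si](C)(C)C(C)(C)C)[C@H](O[Si](CC)(CC)CC)/C(CO[Si](C)(C)C(C)(C)C)=C\CO[Si](CC)(CC)CC
F3 | step 10 | (2Z,4R,5R)-5-(TBSO)-3-[(TBSO)methyl]-4-(triethylsilyloxy)hepta-2,6-dienal | C=C[C@@H](O[Si](C)(C)C(C)(C)C)[C@H](O[Si](CC)(CC)CC)/C(CO[Si](C)(C)C(C)(C)C)=C\C=O
F4 | step 10 | triethylsilyl ether of 15 at the C4 oxygen of the triene | C=C[C@@H](O[Si](C)(C)C(C)(C)C)[C@H](O[Si](CC)(CC)CC)/C(CO[Si](C)(C)C(C)(C)C)=C\C=C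
F5 | step 11 | MOP ether of 15 | C=C[C@@H](O[Si](C)(C)C(C)(C)C)[C@H](OC(C)(C)OC)/C(CO[Si](C)(C)C(C)(C)C)=C\C=C
F6 | step 11 | MOP ether of 16 | CC(C)(C)[Si](C)(C)OC[C@@]1(O[C@H]1C=C)[C@@H](OC(C)(C)OC)[C@H](O[Si](C)(C)C(C)(C)C)C=C
F7 | step 6 | methyl 4-O-TBS-6-deoxy-6-iodo-α-D-fructofuranoside | CO[C@]1(CO)[C@@H](O)[C@H](O[Si](C)(C)C(C)(C)C)[C@@H](CI)O1
F8 | step 6 | methyl 1,4-di-O-TBS-6-deoxy-6-iodo-α-D-fructofuranoside | CO[C@]1(CO[Si](C)(C)C(C)(C)C)[C@@H](O)[C@H](O[Si](C)(C)C(C)(C)C)[C@@H](CI)O1
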